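## Retrosynthetic overview

1. Target ⇒ cut the ether C–O bond at the glycerol CH2. This gives (4E,6E,8E)-dodeca-4,6,8-trien-1-ol and the achiral oxetan-3-yl 4-hydroxybenzoate. One enantioselective oxetane opening forms the ether, frees the CH2OH and creates the only stereocentre, with no protecting groups.
2. Oxetanyl ester ⇒ cut the ester C–O bond: oxetan-3-ol + 4-hydroxybenzoic acid (Mitsunobu, free phenol tolerated).
3. Trienol ⇒ trienoate ⇒ Johnson–Claisen [3,3] (sets 4E) ⇒ bis-allylic alcohol ⇒ (2E,4E)-octa-2,4-dienal + vinyl Grignard (6E and 8E are bought).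
4. Rings: none is formed. The arene and the oxetane are bought, and the oxetane is opened in the last step.

Assumption: the sense of induction of the new step cannot be predicted with certainty. The (R)-catalyst is written as the one giving the (S)-product; if experiment shows the opposite, the equally available (S)-catalyst is used.

## Route

**Step 1**
Reactants: 1 (2E,4E)-octa-2,4-dienal; 2 vinylmagnesium bromide
Product: 3 (±)-(4E,6E)-deca-1,4,6-trien-3-ol
Conditions: CH2=CHMgBr (1.2 equiv, 1 M in THF), THF, −78 → 0 °C; sat. aq NH4Cl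
Reagents that add atoms: vinylmagnesium bromide (2), C=C[Mg]Br
Why: Grignard 1,2-addition to the enal carbonyl is fast at low temperature and leaves the E,E-diene untouched; the new carbinol centre is deliberately racemic because step 2 erases it.

**Step 2**
Reactants: 3 (±)-(4E,6E)-deca-1,4,6-trien-3-ol; 4 triethyl orthoacetate
Product: 6 ethyl (4E,6E,8E)-dodeca-4,6,8-trienoate, via ketene acetal 5 (not isolated)
Conditions: MeC(OEt)3 (7 equiv), EtCO2H (5 mol %), 135–140 °C, EtOH distilled off, Ar, 3 h
Reagents that add atoms: triethyl orthoacetate (4), CC(OCC)(OCC)OCC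
Why: In this Johnson–Claisen orthoester rearrangement, ketene acetal 5 reacts through a chair [3,3] transition state with the dienyl group pseudo-equatorial and bonds at the unsubstituted vinyl terminus, so the new alkene is 4E and conjugated with the existing diene.

**Step 3**
Reactants: 6 ethyl (4E,6E,8E)-dodeca-4,6,8-trienoate
Product: 7 (4E,6E,8E)-dodeca-4,6,8-trien-1-ol
Conditions: LiAlH4 (1.0 equiv), Et2O, 0 °C, 30 min; H2O / 15 % aq NaOH / H2O work-up
Reagents that add atoms: none
Why: This is a standard LiAlH4 ester reduction, and the triene is not conjugated with the carbonyl, so it is inert to hydride and all three E alkenes are kept.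

**Step 4**
Reactants: 8 oxetan-3-ol; 9 4-hydroxybenzoic acid
Product: 10 oxetan-3-yl 4-hydroxybenzoate
Conditions: 9 (1.2 equiv), PPh3 (1.2 equiv), DIAD (1.2 equiv), THF, 0 °C → rt, 12 h
Reagents that add atoms: none
Why: In this Mitsunobu esterification only the carboxylic acid (pKa about 4.5) protonates the betaine and acts as nucleophile, so the phenol (pKa about 9) needs no protection; the neutral medium keeps the oxetane closed and no stereocentre is involved.

**Step 5**
Reactants: 7 (4E,6E,8E)-dodeca-4,6,8-trien-1-ol; 10 oxetan-3-yl 4-hydroxybenzoate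
Product: 11 (2S)-1-[(4E,6E,8E)-dodeca-4,6,8-trien-1-yloxy]-3-hydroxypropan-2-yl 4-hydroxybenzoate (target)
Conditions: 7 (1.5 equiv, excess recovered), (R)-3,3'-bis(2,4,6-triisopropylphenyl)-1,1'-binaphthyl-2,2'-diyl N-(trifluoromethylsulfonyl)phosphoramide (5 mol %), 4 Å MS, toluene/CH2Cl2 4:1 (1 M), 25 °C, Ar, dark, 24–48 h; direct fast chromatography on boric-acid-treated silica
Reagents that add atoms: none
Why: Proposed new method: intermolecular catalytic enantioselective desymmetrising alcoholysis of a prochiral 3-acyloxyoxetane. The N–H acid of the catalyst hydrogen-bonds or protonates the strained oxetane oxygen (ring strain about 106 kJ/mol, best H-bond acceptor in 10), while its phosphoryl or sulfonyl oxygen accepts the O–H of primary alcohol 7, so a bifunctional SN2 backside attack occurs inside the chiral pocket at only one of the two enantiotopic CH2 groups (the pro-S one gives the S product). No bond at the carbinol carbon is made or broken, so the stereocentre arises purely from the choice of CH2 and cannot scramble. The neutral electron-poor phenol and the ester carbonyl are much weaker nucleophiles than the H-bond-activated primary alcohol, and the acid is too weak to protonate the triene at 25 °C. The closest known reaction type is chiral phosphoric acid catalysed oxetane desymmetrisation with thiol-type nucleophiles (intermolecular) or tethered alcohols (intramolecular). The new elements are the intermolecular use of a simple aliphatic alcohol and a 3-aroyloxyoxetane as glycerol synthon.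

## Compound list

1 | (2E,4E)-octa-2,4-dienal | CCC/C=C/C=C/C=O | starting material
2 | vinylmagnesium bromide | C=C[Mg]Br | starting material
3 | (±)-(4E,6E)-deca-1,4,6-trien-3-ol | C=CC(O)/C=C/C=C/CCC | intermediate
4 | triethyl orthoacetate | CC(OCC)(OCC)OCC | starting material
5 | (4E,6E)-3-[(1-ethoxyethenyl)oxy]deca-1,4,6-triene (ketene acetal, not isolated) | C=C(OCC)OC(C=C)/C=C/C=C/CCC | intermediate
6 | ethyl (4E,6E,8E)-dodeca-4,6,8-trienoate | CCOC(=O)CC/C=C/C=C/C=C/CCC | intermediate
7 | (4E,6E,8E)-dodeca-4,6,8-trien-1-ol | OCCC/C=C/C=C/C=C/CCC | intermediate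
8 | oxetan-3-ol | OC1COC1 | starting material
9 | 4-hydroxybenzoic acid | OC(=O)c1ccc(O)cc1 | starting material
10 | oxetan-3-yl 4-hydroxybenzoate | O=C(OC1COC1)c1ccc(O)cc1 | intermediate
11 | (2S)-1-[(4E,6E,8E)-dodeca-4,6,8-trien-1-yloxy]-3-hydroxypropan-2-yl 4-hydroxybenzoate | CCC/C=C/C=C/C=C/CCCOC[C@H](CO)OC(=O)c1ccc(O)cc1 | target

## Step count and risks

Total step count: 5. Longest linear sequence: 4 (steps 1, 2, 3, 5).

### Three steps most likely to fail

**Step 5 (proposed new step).**
- The intermolecular opening may be too slow.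
- The aroyl carbonyl may attack the activated oxetane itself, giving a dioxolanylium ion or orthoester and, after work-up, monoacylglycerol.
- The primary OH of 11 may open a second oxetane.
- Acid or silica may shift the acyl group from O-2 to O-3.
- The enantioselectivity is unknown.

The fallback is known chiral-pool chemistry. It sets out from 7 and comes back at 11.
- 7 is mesylated (MsCl, Et3N, CH2Cl2, 0 °C) to (4E,6E,8E)-dodeca-4,6,8-trien-1-yl methanesulfonate F1.
- F1 alkylates the alkoxide of bought (R)-solketal (NaH, DMF, 0 °C → rt) to give (R)-4-{[(4E,6E,8E)-dodeca-4,6,8-trien-1-yloxy]methyl}-2,2-dimethyl-1,3-dioxolane F2.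
- 80 % aq AcOH at 40 °C removes the acetonide to give (S)-3-[(4E,6E,8E)-dodeca-4,6,8-trien-1-yloxy]propane-1,2-diol F3.
- TBSCl/imidazole (CH2Cl2, −20 °C) silylates only the primary hydroxyl, giving (R)-1-[(tert-butyldimethylsilyl)oxy]-3-[(4E,6E,8E)-dodeca-4,6,8-trien-1-yloxy]propan-2-ol F4.
- Steglich esterification with bought 4-[(tert-butyldimethylsilyl)oxy]benzoic acid (EDC·HCl, 4-(dimethylamino)pyridine, CH2Cl2) gives (R)-1-[(tert-butyldimethylsilyl)oxy]-3-[(4E,6E,8E)-dodeca-4,6,8-trien-1-yloxy]propan-2-yl 4-[(tert-butyldimethylsilyl)oxy]benzoate F5.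
- HF·pyridine in THF/pyridine at 0 °C removes both silyl groups without acyl shift and delivers 11. The solketal stereocentre is never touched.

**Step 2.**
- The bis-allylic alcohol can ionise under hot acid.
- Some [3,3] shift may run through the internal alkene.
- A few percent of the 4Z isomer would be hard to remove.

The fallback replaces the sigmatropic approach by olefination. It sets out from 1 and comes back at 7.
- The ylide from bought (3-carboxypropyl)triphenylphosphonium bromide (NaN(SiMe3)2, 2.1 equiv, THF, −78 °C → rt) condenses with 1 to give mainly (4Z,6E,8E)-dodeca-4,6,8-trienoic acid F6.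
- Iodine (I2, 3 mol %, hexane/CH2Cl2, daylight) equilibrates it to (4E,6E,8E)-dodeca-4,6,8-trienoic acid F7, which is purified by low-temperature crystallisation.
- LiAlH4 in Et2O reduces F7 to 7.

**Step 4.**
- Displacement at the four-membered-ring carbinol can be sluggish.
- Some phenol O-alkylation or oligoester may form.
- Removing the phosphorus by-product from polar 10 can be tedious.

The fallback switches from alcohol activation to acyl activation with a masked phenol. It sets out from 8 and comes back at 10.
- 8 is acylated with bought 4-acetoxybenzoic acid (EDC·HCl, 4-(dimethylamino)pyridine, CH2Cl2, rt) to give oxetan-3-yl 4-acetoxybenzoate F8.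
- Pyrrolidine (1.1 equiv, MeCN, 0 °C → rt) aminolyses only the aryl acetate and gives 10.

## Further compounds

F1 | step 5 | (4E,6E,8E)-dodeca-4,6,8-trien-1-yl methanesulfonate | CCC/C=C/C=C/C=C/CCCOS(C)(=O)=O
F2 | step 5 | (R)-4-{[(4E,6E,8E)-dodeca-4,6,8-trien-1-yloxy]methyl}-2,2-dimethyl-1,3-dioxolane | CCC/C=C/C=C/C=C/CCCOC[C@@H]1COC(C)(C)O1
F3 | step 5 | (S)-3-[(4E,6E,8E)-dodeca-4,6,8-trien-1-yloxy]propane-1,2-diol | CCC/C=C/C=C/C=C/CCCOC[C@H](CO)O
F4 | step 5 | (R)-1-[(tert-butyldimethylsilyl)oxy]-3-[(4E,6E,8E)-dodeca-4,6,8-trien-1-yloxy]propan-2-ol | CCC/C=C/C=C/C=C/CCCOC[C@H](CO[Si](C)(C)C(C)(C)C)O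
F5 | step 5 | (R)-1-[(tert-butyldimethylsilyl)oxy]-3-[(4E,6E,8E)-dodeca-4,6,8-trien-1-yloxy]propan-2-yl 4-[(tert-butyldimethylsilyl)oxy]benzoate | CCC/C=C/C=C/C=C/CCCOC[C@H](CO[Si](C)(C)C(C)(C)C)OC(=O)c1ccc(O[Si](C)(C)C(C)(C)C)cc1
F6 | step 2 | (4Z,6E,8E)-dodeca-4,6,8-trienoic acid | CCC/C=C/C=C/C=C\CCC(=O)O
F7 | step 2 | (4E,6E,8E)-dodeca-4,6,8-trienoic acid | CCC/C=C/C=C/C=C/CCC(=O)O
F8 | step 4 | oxetan-3-yl 4-acetoxybenzoate | CC(=O)Oc1ccc(cc1)C(=O)OC1COC1
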